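**Plan**

1. Rings: A = benzene ring of the benzofuran, B = furan ring, C = benzene ring of the chroman, D = dihydropyran ring. Retrosynthetic cuts, in order: the three aryl O–Si bonds; ring B at C3a–C3 and O1–C2 (to an ortho-iodophenol carrying ring A and an arylacetylene carrying rings C and D); the C7–CMe2 bond on ring A (aromatic Claisen, back to a prenyl ether); ring D at C4–C3 and O1–C8a (to a 2,6-dibromobenzyl bromide and isobutylene oxide).
2. Enabling feature: in ring C, the carbon C4a carries the benzylic C4 of ring D, and its two ortho neighbours are C8a (bearing O1 of ring D) and C5 (bearing ring B). Ring C is therefore a 4-oxy-2,6-dibromobenzyl unit with a mirror plane through C4a and C7. Its benzylic carbon (nucleophile) and either C–Br (electrophile) match the CH2 (electrophile) and O (nucleophile) of the epoxide, and the bromide not used is left as the C5 handle.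
3. Forward order: ring D is closed first by this [3+3] annulation, then the alkyne is put on C5. Separately, ring A is iodinated, O-prenylated and rearranged. Ring B is closed last and joins the halves, followed by global desilylation.
4. Stereochemistry: the target has no stereocentre and no stereogenic double bond, so nothing has to be set.

Key step: step 3

Assumption: 3,5-dibromo-4-methylphenol, phloroglucinol, isobutylene oxide, ethynyltrimethylsilane and prenol are taken as purchasable.

**Route**

Step 1
Reactants: 1 3,5-dibromo-4-methylphenol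
Product: 2 (3,5-dibromo-4-methylphenoxy)triisopropylsilane
Conditions: TIPSCl, imidazole, DMF, 23 °C
Reagents that add atoms: triisopropylsilyl chloride (TIPSCl), CC(C)[Si](Cl)(C(C)C)C(C)C
Why: Imidazole-promoted O-silylation (silyl ether protection) masks the only acidic proton before the radical and organomagnesium steps, and the hindered triisopropylsilyl ether should resist the tert-butoxide of step 3.

Step 2
Reactants: 2 (3,5-dibromo-4-methylphenoxy)triisopropylsilane
Product: 3 [3,5-dibromo-4-(bromomethyl)phenoxy]triisopropylsilane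
Conditions: NBS (1.05 equiv), AIBN (cat.), PhCF3, 85 °C
Reagents that add atoms: N-bromosuccinimide (NBS), O=C1CCC(=O)N1Br
Why: Wohl–Ziegler benzylic bromination should be selective because the benzylic radical is the only stabilised radical available and the two ring bromines deactivate the arene toward ionic ring bromination.

Step 3
Reactants: 3 [3,5-dibromo-4-(bromomethyl)phenoxy]triisopropylsilane; 4 2,2-dimethyloxirane (isobutylene oxide)
Product: 7 [(5-bromo-2,2-dimethylchroman-7-yl)oxy]triisopropylsilane, via benzylic Grignard reagent 5 (not isolated), via bromomagnesium tertiary alkoxide 6 (not isolated)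
Conditions: Mg, Et2O, 0 °C; cannulated off excess Mg into 4 (1.5 equiv), CuI (10 mol%), THF, −30 to 20 °C; then same flask: NaOtBu (2.2 equiv), Pd(OAc)2 (5 mol%), (±)-Tol-BINAP (6 mol%), toluene, ethers distilled off, 90 °C
Reagents that add atoms: none
Why: Magnesium inserts into the benzylic C–Br bond of 3 much faster than into the aryl C–Br bonds, the benzylcopper species formed with CuI opens 4 by SN2 attack at its unsubstituted CH2 (new C4–C3 bond of ring D), and the tertiary alkoxide 6, freed from magnesium by NaOtBu, is arylated by zerovalent palladium through oxidative addition into an ortho C–Br bond, alkoxide coordination and C–O reductive elimination (new O1–C8a bond). The closest known reaction types are the copper-catalysed opening of isobutylene oxide by benzylic Grignard reagents and the Buchwald–Hartwig intramolecular etherification of 4-(2-bromoaryl)-2-methylbutan-2-ols to 2,2-dimethylchromans, telescoped here into a formal [3+3] annulation. Ring D closes by C–O reductive elimination from a seven-membered aryl(alkoxo)palladium chelate, formally a 6-exo ipso substitution at C8a. No stereocentre is formed. The step needs attack at the CH2 and not at the quaternary carbon of the epoxide, which copper catalysis at low temperature should secure against Lewis-acid isomerisation to isobutyraldehyde, and it needs a single ring closure, which the substrate secures because its two C–Br bonds are symmetry-equivalent and only one alkoxide is present, so the untouched bromide stays as the C5 handle. The tertiary alkoxide has no hydrogen on its carbinol carbon, so β-hydride elimination and reductive debromination should not compete.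

Step 4
Reactants: 7 [(5-bromo-2,2-dimethylchroman-7-yl)oxy]triisopropylsilane; 8 ethynyltrimethylsilane
Product: 9 triisopropyl({2,2-dimethyl-5-[(trimethylsilyl)ethynyl]chroman-7-yl}oxy)silane
Conditions: Pd(PhCN)2Cl2 (3 mol%), P(t-Bu)3·HBF4 (6 mol%), CuI (2 mol%), i-Pr2NH, dioxane, 50 °C
Reagents that add atoms: none
Why: Sonogashira coupling of the remaining aryl bromide, with the bulky electron-rich phosphine speeding oxidative addition at the ortho-substituted C5–Br bond.

Step 5
Reactants: 9 triisopropyl({2,2-dimethyl-5-[(trimethylsilyl)ethynyl]chroman-7-yl}oxy)silane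
Product: 10 [(5-ethynyl-2,2-dimethylchroman-7-yl)oxy]triisopropylsilane
Conditions: K2CO3 (0.2 equiv), MeOH/THF, 0 °C
Reagents that add atoms: none
Why: Methoxide-mediated protodesilylation cleaves the alkynyl C–Si bond much faster than the hindered aryl O–Si(i-Pr)3 bond under catalytic carbonate at 0 °C.

Step 6
Reactants: 11 phloroglucinol (benzene-1,3,5-triol)
Product: 12 3,5-bis(tert-butyldimethylsilyloxy)phenol
Conditions: TBSCl (2.0 equiv), imidazole, DMF, 0 to 23 °C; chromatographic separation from mono- and tris-silyl ethers
Reagents that add atoms: tert-butyldimethylsilyl chloride (TBSCl), CC(C)(C)[Si](C)(C)Cl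
Why: Statistical O-silylation of the threefold-symmetric triol can give only one bis-silyl ether, which should be separable from the recyclable mono- and tris-ethers.

Step 7
Reactants: 12 3,5-bis(tert-butyldimethylsilyloxy)phenol
Product: 13 2-iodo-3,5-bis(tert-butyldimethylsilyloxy)phenol
Conditions: I2 (1.0 equiv), NaHCO3, THF/H2O, 0 °C
Reagents that add atoms: iodine, II
Why: Electrophilic aromatic iodination of the phenol should occur ortho to the free hydroxyl because the para carbon is shielded by two flanking OTBS groups, and one equivalent of iodine limits di-iodination.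

Step 8
Reactants: 13 2-iodo-3,5-bis(tert-butyldimethylsilyloxy)phenol; 14 3-methylbut-2-en-1-ol (prenol)
Product: 15 2-iodo-1-(3-methylbut-2-en-1-yloxy)-3,5-bis(tert-butyldimethylsilyloxy)benzene
Conditions: PPh3, DIAD, THF, 0 to 23 °C
Reagents that add atoms: none
Why: Mitsunobu etherification under neutral conditions should give the primary prenyl ether without exposing the aryl silyl ethers to a phenoxide or carbonate base.

Step 9
Reactants: 15 2-iodo-1-(3-methylbut-2-en-1-yloxy)-3,5-bis(tert-butyldimethylsilyloxy)benzene
Product: 17 2-iodo-6-(2-methylbut-3-en-2-yl)-3,5-bis(tert-butyldimethylsilyloxy)phenol, via ortho-dienone 16 (not isolated)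
Conditions: PhNEt2, 170 °C, argon
Reagents that add atoms: none
Why: The aromatic Claisen rearrangement ([3,3]-sigmatropic shift) delivers the allyl unit with inversion, as a 1,1-dimethylallyl group, to the only free ortho carbon (the other carries iodine), and the amine solvent speeds enolisation of 16 so that a second Cope shift to the para carbon, itself shielded by two OTBS groups, should not compete.

Step 10
Reactants: 17 2-iodo-6-(2-methylbut-3-en-2-yl)-3,5-bis(tert-butyldimethylsilyloxy)phenol; 10 [(5-ethynyl-2,2-dimethylchroman-7-yl)oxy]triisopropylsilane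
Product: 19 4,6-bis(tert-butyldimethylsilyloxy)-2-[2,2-dimethyl-7-(triisopropylsilyloxy)chroman-5-yl]-7-(2-methylbut-3-en-2-yl)benzofuran, via ortho-alkynylphenol 18 (not isolated)
Conditions: Pd(PPh3)2Cl2 (5 mol%), CuI (10 mol%), Et3N, DMF, degassed, 25 to 75 °C
Reagents that add atoms: none
Why: Domino Sonogashira coupling at the C–I bond (C3a–C3 bond) and copper/palladium-promoted 5-endo-dig hydroalkoxylation of the alkyne by the neighbouring phenol (O1–C2 bond), the Castro–Stephens/Sonogashira benzofuran annulation, should close ring B and join the two halves.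

Step 11
Reactants: 19 4,6-bis(tert-butyldimethylsilyloxy)-2-[2,2-dimethyl-7-(triisopropylsilyloxy)chroman-5-yl]-7-(2-methylbut-3-en-2-yl)benzofuran
Product: 20 2-(7-hydroxy-2,2-dimethylchroman-5-yl)-7-(2-methylbut-3-en-2-yl)benzofuran-4,6-diol (target)
Conditions: TBAF (3.5 equiv), AcOH (3.5 equiv), THF, 0 to 23 °C, argon
Reagents that add atoms: none
Why: Fluoride-induced cleavage of the three aryl silyl ethers, buffered with acetic acid so that the electron-rich phenoxides are protonated at once, should leave the 1,1-dimethylallyl group and the chroman untouched because no strong acid is present.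

**Compound list**

1 | 3,5-dibromo-4-methylphenol | Cc1c(Br)cc(O)cc1Br | starting material
2 | (3,5-dibromo-4-methylphenoxy)triisopropylsilane | Cc1c(Br)cc(O[Si](C(C)C)(C(C)C)C(C)C)cc1Br | intermediate
3 | [3,5-dibromo-4-(bromomethyl)phenoxy]triisopropylsilane | BrCc1c(Br)cc(O[Si](C(C)C)(C(C)C)C(C)C)cc1Br | intermediate
4 | 2,2-dimethyloxirane (isobutylene oxide) | CC1(C)CO1 | starting material
5 | [2,6-dibromo-4-(triisopropylsilyloxy)benzyl]magnesium bromide (formed in the flask, not isolated) | Br[Mg]Cc1c(Br)cc(O[Si](C(C)C)(C(C)C)C(C)C)cc1Br | intermediate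
6 | bromomagnesium 4-[2,6-dibromo-4-(triisopropylsilyloxy)phenyl]-2-methylbutan-2-olate (formed in the flask, not isolated) | CC(C)(CCc1c(Br)cc(O[Si](C(C)C)(C(C)C)C(C)C)cc1Br)O[Mg]Br | intermediate
7 | [(5-bromo-2,2-dimethylchroman-7-yl)oxy]triisopropylsilane | CC1(C)CCc2c(Br)cc(O[Si](C(C)C)(C(C)C)C(C)C)cc2O1 | intermediate
8 | ethynyltrimethylsilane | C#C[Si](C)(C)C | starting material
9 | triisopropyl({2,2-dimethyl-5-[(trimethylsilyl)ethynyl]chroman-7-yl}oxy)silane | C[Si](C)(C)C#Cc1cc(O[Si](C(C)C)(C(C)C)C(C)C)cc2OC(C)(C)CCc12 | intermediate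
10 | [(5-ethynyl-2,2-dimethylchroman-7-yl)oxy]triisopropylsilane | C#Cc1cc(O[Si](C(C)C)(C(C)C)C(C)C)cc2OC(C)(C)CCc12 | intermediate
11 | phloroglucinol (benzene-1,3,5-triol) | Oc1cc(O)cc(O)c1 | starting material
12 | 3,5-bis(tert-butyldimethylsilyloxy)phenol | Oc1cc(O[Si](C)(C)C(C)(C)C)cc(O[Si](C)(C)C(C)(C)C)c1 | intermediate
13 | 2-iodo-3,5-bis(tert-butyldimethylsilyloxy)phenol | Oc1c(I)c(O[Si](C)(C)C(C)(C)C)cc(O[Si](C)(C)C(C)(C)C)c1 | intermediate
14 | 3-methylbut-2-en-1-ol (prenol) | CC(C)=CCO | starting material
15 | 2-iodo-1-(3-methylbut-2-en-1-yloxy)-3,5-bis(tert-butyldimethylsilyloxy)benzene | CC(C)=CCOc1cc(O[Si](C)(C)C(C)(C)C)cc(O[Si](C)(C)C(C)(C)C)c1I | intermediate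
16 | 2-iodo-6-(2-methylbut-3-en-2-yl)-3,5-bis(tert-butyldimethylsilyloxy)cyclohexa-2,4-dien-1-one (racemic, formed in the flask, not isolated) | C=CC(C)(C)C1C(=O)C(I)=C(O[Si](C)(C)C(C)(C)C)C=C1O[Si](C)(C)C(C)(C)C | intermediate
17 | 2-iodo-6-(2-methylbut-3-en-2-yl)-3,5-bis(tert-butyldimethylsilyloxy)phenol | C=CC(C)(C)c1c(O)c(I)c(O[Si](C)(C)C(C)(C)C)cc1O[Si](C)(C)C(C)(C)C | intermediate
18 | 2-{[2,2-dimethyl-7-(triisopropylsilyloxy)chroman-5-yl]ethynyl}-6-(2-methylbut-3-en-2-yl)-3,5-bis(tert-butyldimethylsilyloxy)phenol (formed in the flask, not isolated) | C=CC(C)(C)c1c(O)c(C#Cc2cc(O[Si](C(C)C)(C(C)C)C(C)C)cc3OC(C)(C)CCc23)c(O[Si](C)(C)C(C)(C)C)cc1O[Si](C)(C)C(C)(C)C | intermediate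
19 | 4,6-bis(tert-butyldimethylsilyloxy)-2-[2,2-dimethyl-7-(triisopropylsilyloxy)chroman-5-yl]-7-(2-methylbut-3-en-2-yl)benzofuran | C=CC(C)(C)c1c(O[Si](C)(C)C(C)(C)C)cc(O[Si](C)(C)C(C)(C)C)c2cc(-c3cc(O[Si](C(C)C)(C(C)C)C(C)C)cc4c3CCC(C)(C)O4)oc12 | intermediate
20 | 2-(7-hydroxy-2,2-dimethylchroman-5-yl)-7-(2-methylbut-3-en-2-yl)benzofuran-4,6-diol | C=CC(C)(C)c1c(O)cc(O)c2cc(-c3cc(O)cc4c3CCC(C)(C)O4)oc12 | target

**Step count and risks**

Total steps: 11. Longest linear sequence: 7 steps (steps 1, 2, 3, 4, 5, 10, 11); the second branch (steps 6 to 9) joins at step 10.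

Steps most likely to fail:

Step 3. What may go wrong: Wurtz-type homocoupling during magnesium insertion; Lewis-acid isomerisation of the epoxide to isobutyraldehyde before the C–C bond forms; stalling of the palladium cycle in the presence of magnesium and copper salts; loss of the silyl ether to tert-butoxide. The fallback builds the side chain by enolate alkylation and methyl addition instead of epoxide opening, and closes the ring as a separate step on an isolated alcohol. It sets out from 3. The lithium enolate of ethyl acetate (LDA, EtOAc, THF, −78 °C) is alkylated by 3 to give ethyl 3-[2,6-dibromo-4-(triisopropylsilyloxy)phenyl]propanoate F1. Excess MeMgBr (THF, 0 °C) converts it into 4-[2,6-dibromo-4-(triisopropylsilyloxy)phenyl]-2-methylbutan-2-ol F2, the protonated form of 6. This alcohol is cyclised with Pd(OAc)2, (±)-Tol-BINAP and K2CO3 in toluene at 100 °C, and the fallback comes back to the route at 7.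

Step 9. What may go wrong: a second Cope shift to the para carbon; abnormal Claisen isomerisation of the side chain; thermal loss of iodine; addition of the new phenol to the vinyl group. The fallback replaces the sigmatropic shift by a cross-coupling. It sets out from 13. NBS (CH2Cl2, −40 °C) brominates the remaining carbon ortho to the hydroxyl to give 2-bromo-6-iodo-3,5-bis(tert-butyldimethylsilyloxy)phenol F3. Chemoselective Sonogashira coupling and annulation at the C–I bond with 10 (conditions of step 10) gives 7-bromo-4,6-bis(tert-butyldimethylsilyloxy)-2-[2,2-dimethyl-7-(triisopropylsilyloxy)chroman-5-yl]benzofuran F4. A γ-selective (branched) Suzuki–Miyaura coupling with prenylboronic acid pinacol ester (CC(C)=CCB1OC(C)(C)C(C)(C)O1; Pd(OAc)2, bulky biarylphosphine, K3PO4, THF/H2O) then installs the 1,1-dimethylallyl group, and the fallback comes back to the route at 19.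

Step 10. What may go wrong: slow oxidative addition and transmetalation at the doubly ortho-substituted, electron-rich C–I bond; oxidative homocoupling of the alkyne; incomplete ring closure by the hindered phenol. The fallback changes the order of events so that the coupling is run on a less hindered, phenol-free iodide. It sets out from 15 and 10. Their Sonogashira coupling (Pd(PPh3)2Cl2, CuI, Et3N, DMF, 50 °C) gives 2-{[2,2-dimethyl-7-(triisopropylsilyloxy)chroman-5-yl]ethynyl}-1-(3-methylbut-2-en-1-yloxy)-3,5-bis(tert-butyldimethylsilyloxy)benzene F5. Heating in PhNEt2 at 170 °C moves the allyl unit to the only free ortho carbon and so gives 18, which is cycloisomerised with catalytic CuI and Et3N, and the fallback comes back to the route at 19.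

**Further compounds**

F1 | step 3 | ethyl 3-[2,6-dibromo-4-(triisopropylsilyloxy)phenyl]propanoate | CCOC(=O)CCc1c(Br)cc(O[Si](C(C)C)(C(C)C)C(C)C)cc1Br
F2 | step 3 | 4-[2,6-dibromo-4-(triisopropylsilyloxy)phenyl]-2-methylbutan-2-ol | CC(C)(O)CCc1c(Br)cc(O[Si](C(C)C)(C(C)C)C(C)C)cc1Br
F3 | step 9 | 2-bromo-6-iodo-3,5-bis(tert-butyldimethylsilyloxy)phenol | Oc1c(I)c(O[Si](C)(C)C(C)(C)C)cc(O[Si](C)(C)C(C)(C)C)c1Br
F4 | step 9 | 7-bromo-4,6-bis(tert-butyldimethylsilyloxy)-2-[2,2-dimethyl-7-(triisopropylsilyloxy)chroman-5-yl]benzofuran | Brc1c(O[Si](C)(C)C(C)(C)C)cc(O[Si](C)(C)C(C)(C)C)c2cc(-c3cc(O[Si](C(C)C)(C(C)C)C(C)C)cc4c3CCC(C)(C)O4)oc12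
F5 | step 10 | 2-{[2,2-dimethyl-7-(triisopropylsilyloxy)chroman-5-yl]ethynyl}-1-(3-methylbut-2-en-1-yloxy)-3,5-bis(tert-butyldimethylsilyloxy)benzene | CC(C)=CCOc1cc(O[Si](C)(C)C(C)(C)C)cc(O[Si](C)(C)C(C)(C)C)c1C#Cc1cc(O[Si](C(C)C)(C(C)C)C(C)C)cc2OC(C)(C)CCc12
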